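**Plan**

1. Numbering: rings A and C form the chroman (O1, C2, C3, C4, C4a, C5 to C8, C8a); ring B is the quinone (C1' on C3, C2' and C5' the carbonyls, C6' the CH). The retrosynthesis first removes the MOM group from O6, then cuts ring B at C1'–C2' (Moore ring expansion) and C5'–C6' (acetylide addition to dimethyl squarate) and removes C6' (from CBr4), leaving C1' as a CH2OH group on C3.
2. The central cut is O1–C8a. It is possible because C3 sits in ring C between C2 (bound to O1) and C4 (bound to C4a of ring A) and carries only the one-carbon stub C1'. C3 is therefore the middle carbon of a prochiral 2-benzylpropane-1,3-diol whose two CH2OH arms are C2 and C1', with a leaving group on C8a.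
3. The diol is cut at C3–C4 (Knoevenagel) and C4–C4a (ortho-formylation), and O6 comes from para-oxidation, leading back to diethyl malonate, formaldehyde and 2,3-dimethoxyphenol.
4. Forward: ring A is elaborated first (steps 1–7), ring C is closed in step 8, ring B is built last (steps 11–12), and the phenol is unmasked in step 13.
5. Stereochemistry: the only stereocentre, C3 (S), is set in step 8 by the chiral ligand on palladium choosing between the enantiotopic hydroxymethyl groups. It is then carried through the aldehyde stage under base-free conditions.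

Key step: step 8

Assumption: the sense of induction of the spiro ligand must be fixed by a pilot cyclisation; "SDP(O)" [7-(diphenylphosphino)-7'-(diphenylphosphoryl)-1,1'-spirobiindane] stands for whichever antipode delivers the (S)-alcohol 13.

**Route**

Step 1
Reactants: 1 2,3-dimethoxyphenol
Product: 3 2,3-dimethoxybenzene-1,4-diol, via 2,3-dimethoxy-1,4-benzoquinone 2 (not isolated)
Conditions: (KSO3)2NO (2.2 equiv), KH2PO4, H2O/acetone, 0 °C to rt; EtOAc extract shaken with aq Na2S2O4, rt
Reagents that add atoms: potassium nitrosodisulfonate (KSO3)2NO, [K+].[K+].[O]N(S(=O)(=O)[O-])S(=O)(=O)[O-]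
Why: Teuber oxidation of a phenol with a free para position should give the para-quinone, which dithionite reduces at once to the symmetric hydroquinone.

Step 2
Reactants: 3 2,3-dimethoxybenzene-1,4-diol
Product: 4 2,3-dimethoxy-4-(methoxymethoxy)phenol
Conditions: NaH (1.0 equiv), THF/DMF, 0 °C, argon; MOMCl (1.0 equiv), 0 °C to rt
Reagents that add atoms: chloromethyl methyl ether, COCCl
Why: Williamson etherification of the monophenoxide of a symmetric diol, in which both hydroxyls are equivalent so that only the degree of alkylation has to be held by stoichiometry, with the separable bis-ether and unreacted diol returned to the sequence.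

Step 3
Reactants: 4 2,3-dimethoxy-4-(methoxymethoxy)phenol
Product: 6 2-hydroxy-3,4-dimethoxy-5-(methoxymethoxy)benzaldehyde, via 2-(hydroxymethyl)-5,6-dimethoxy-4-(methoxymethoxy)phenol 5 (not isolated)
Conditions: MgCl2 (2 equiv), Et3N (4 equiv), (CH2O)n (6 equiv), MeCN, reflux; cold aq citric acid work-up
Reagents that add atoms: paraformaldehyde (formaldehyde), C=O
Why: Casnati–Skattebøl ortho-formylation, in which the magnesium phenoxide directs formaldehyde to the only free ortho position and a second formaldehyde oxidises the benzylic alkoxide by hydride transfer, the basic medium leaving the MOM ether intact.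

Step 4
Reactants: 6 2-hydroxy-3,4-dimethoxy-5-(methoxymethoxy)benzaldehyde; 7 diethyl malonate
Product: 9 ethyl 7,8-dimethoxy-6-(methoxymethoxy)-2-oxo-2H-chromene-3-carboxylate, via diethyl arylidenemalonate 8 (not isolated)
Conditions: piperidine (0.1 equiv), AcOH (0.1 equiv), EtOH, reflux
Reagents that add atoms: none
Why: Knoevenagel condensation followed by spontaneous lactonisation of the ortho-phenol onto the cis ester is the standard entry to coumarin-3-carboxylates from salicylaldehydes.

Step 5
Reactants: 9 ethyl 7,8-dimethoxy-6-(methoxymethoxy)-2-oxo-2H-chromene-3-carboxylate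
Product: 10 ethyl 7,8-dimethoxy-6-(methoxymethoxy)-2-oxochromane-3-carboxylate (racemic)
Conditions: NaBH4 (1.2 equiv), THF/EtOH, 0 °C
Reagents that add atoms: none
Why: Conjugate hydride reduction of the doubly activated C3=C4 bond of a coumarin-3-carboxylate by NaBH4 is established, the C3 centre formed is irrelevant because it becomes the prochiral carbon, and any lactone-opened malonate would converge in step 6.

Step 6
Reactants: 10 ethyl 7,8-dimethoxy-6-(methoxymethoxy)-2-oxochromane-3-carboxylate
Product: 11 2-[3-hydroxy-2-(hydroxymethyl)propyl]-5,6-dimethoxy-4-(methoxymethoxy)phenol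
Conditions: LiAlH4 (3 equiv), THF, 0 °C to reflux; aq potassium sodium tartrate work-up
Reagents that add atoms: none
Why: Exhaustive LiAlH4 reduction of the aryl lactone and the ethyl ester should give the two primary alcohols and release the phenol, the aryl ethers and the MOM acetal being inert to hydride.

Step 7
Reactants: 11 2-[3-hydroxy-2-(hydroxymethyl)propyl]-5,6-dimethoxy-4-(methoxymethoxy)phenol
Product: 12 2-[3-hydroxy-2-(hydroxymethyl)propyl]-5,6-dimethoxy-4-(methoxymethoxy)phenyl trifluoromethanesulfonate
Conditions: PhNTf2 (1.05 equiv), Et3N (1.5 equiv), DMAP (4-(dimethylamino)pyridine, 0.05 equiv), CH2Cl2, 0 °C to rt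
Reagents that add atoms: N-phenylbis(trifluoromethanesulfonimide), O=S(=O)(N(c1ccccc1)S(=O)(=O)C(F)(F)F)C(F)(F)F
Why: Chemoselective O-triflation, since the mild triflyl donor reacts with the amine-generated phenoxide and leaves neutral primary alcohols untouched.

Step 8
Reactants: 12 2-[3-hydroxy-2-(hydroxymethyl)propyl]-5,6-dimethoxy-4-(methoxymethoxy)phenyl trifluoromethanesulfonate
Product: 13 [(3S)-7,8-dimethoxy-6-(methoxymethoxy)-3,4-dihydro-2H-chromen-3-yl]methanol
Conditions: Pd(OAc)2 (5 mol %), SDP(O) (7.5 mol %), Cs2CO3 (1.5 equiv), degassed toluene, 80 °C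
Reagents that add atoms: none
Why: Proposed new method: Pd(OAc)2 is reduced by the phosphine to zerovalent palladium, which inserts into the C8a–OTf bond to give a cationic aryl complex of divalent palladium; carbonate then delivers one CH2O arm to the metal and C–O reductive elimination forms O1–C8a, the closest known reaction type being the palladium- or copper-catalysed enantioselective desymmetrising O-arylation of 2-(2-bromobenzyl)propane-1,3-diols to chroman-3-ylmethanols, from which this step differs only in the leaving group (a triflate, itself an established partner in Pd(OAc)2/bisphosphine/Cs2CO3 couplings with heteroatom nucleophiles). Ring C closes in a six-membered exo mode by reductive elimination from a seven-membered aryl(alkoxo)palladium chelate, the only closure the tether permits. The new stereocentre C3 is set by the chiral ligand, which discriminates the two enantiotopic hydroxymethyl groups (C2 against C1') during alkoxide binding and reductive elimination and should give the (S)-alcohol. The step needs enantiotopic-group selectivity, C–O reductive elimination faster than β-hydride elimination, and a triflate that survives the base; the hemilabile P,O ligand, the weakly nucleophilic Cs2CO3 in non-polar toluene and the single electrophilic site of 12 are counted on for this, and a second arylation is impossible.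

Step 9
Reactants: 13 [(3S)-7,8-dimethoxy-6-(methoxymethoxy)-3,4-dihydro-2H-chromen-3-yl]methanol
Product: 14 (3R)-7,8-dimethoxy-6-(methoxymethoxy)-3,4-dihydro-2H-chromene-3-carbaldehyde
Conditions: TEMPO ((2,2,6,6-tetramethylpiperidin-1-yl)oxyl, 0.1 equiv), PhI(OAc)2 (1.1 equiv), CH2Cl2, rt; crude aldehyde used at once
Reagents that add atoms: none
Why: TEMPO-catalysed oxoammonium oxidation stops at the aldehyde and runs without base, so that C3 (alpha to the carbonyl and beta to O1) should not be scrambled by enolisation or retro-oxa-Michael opening; the descriptor changes to R only because the priorities change.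

Step 10
Reactants: 14 (3R)-7,8-dimethoxy-6-(methoxymethoxy)-3,4-dihydro-2H-chromene-3-carbaldehyde
Product: 15 (3S)-3-(2,2-dibromoethenyl)-7,8-dimethoxy-6-(methoxymethoxy)-3,4-dihydro-2H-chromene
Conditions: CBr4 (2 equiv), PPh3 (2 equiv), Zn dust (2 equiv), CH2Cl2, rt (reagent preformed); then 14, 0 °C
Reagents that add atoms: carbon tetrabromide, BrC(Br)(Br)Br
Why: Corey–Fuchs dibromo-olefination (Wittig reaction of Ph3P=CBr2) in its zinc variant is non-basic and avoids Ph3PBr2 and HBr, which should preserve both the C3 configuration and the MOM ether.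

Step 11
Reactants: 15 (3S)-3-(2,2-dibromoethenyl)-7,8-dimethoxy-6-(methoxymethoxy)-3,4-dihydro-2H-chromene; 16 dimethyl squarate
Product: 18 4-hydroxy-2,3-dimethoxy-4-{[(3S)-7,8-dimethoxy-6-(methoxymethoxy)-3,4-dihydro-2H-chromen-3-yl]ethynyl}cyclobut-2-en-1-one (both epimers at the carbinol carbon), via lithium acetylide 17 (not isolated)
Conditions: n-BuLi (2.0 equiv), THF, -78 °C, 1 h; then 16 (1.1 equiv) in THF, -78 °C; aq NH4Cl at -78 °C
Reagents that add atoms: none
Why: Second stage of the Corey–Fuchs sequence run as a one-flask acetylide trapping, in which bromine–lithium exchange, Fritsch–Buttenberg–Wiechell rearrangement and deprotonation give the lithium acetylide, whose 1,2-addition to one of the two equivalent carbonyls of dimethyl squarate is the standard entry to 4-alkynyl-4-hydroxycyclobutenones; exactly two equivalents of n-BuLi leave no free alkyllithium to attack the squarate, alkylation by the 1-bromobutane formed is negligible at -78 °C, and the new carbinol centre is destroyed in step 12.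

Step 12
Reactants: 18 4-hydroxy-2,3-dimethoxy-4-{[(3S)-7,8-dimethoxy-6-(methoxymethoxy)-3,4-dihydro-2H-chromen-3-yl]ethynyl}cyclobut-2-en-1-one
Product: 20 2,3-dimethoxy-5-[(3S)-7,8-dimethoxy-6-(methoxymethoxy)-3,4-dihydro-2H-chromen-3-yl]cyclohexa-2,5-diene-1,4-dione, via enynylketene 19 (not isolated)
Conditions: degassed p-xylene (0.01 M), reflux (138 °C)
Reagents that add atoms: none
Why: Moore rearrangement, in which conrotatory opening with the hydroxyl turning outward places the alkyne next to the ketene, six-membered closure gives a diradical and hydrogen transfer from O–H yields the quinone without any oxidant near ring A.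

Step 13
Reactants: 20 2,3-dimethoxy-5-[(3S)-7,8-dimethoxy-6-(methoxymethoxy)-3,4-dihydro-2H-chromen-3-yl]cyclohexa-2,5-diene-1,4-dione
Product: 21 5-[(3S)-6-hydroxy-7,8-dimethoxy-3,4-dihydro-2H-chromen-3-yl]-2,3-dimethoxycyclohexa-2,5-diene-1,4-dione (CNP0302517.1)
Conditions: p-TsOH·H2O (0.3 equiv), MeOH, 40 °C
Reagents that add atoms: none
Why: Acid-catalysed acetal exchange removes the aryl MOM ether as volatile dimethoxymethane, methanol being chosen because any exchange at the quinone methoxy groups is degenerate.

**Compound list**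

1 | 2,3-dimethoxyphenol | COc1cccc(O)c1OC | starting material
2 | 2,3-dimethoxy-1,4-benzoquinone (not isolated) | COC1=C(OC)C(=O)C=CC1=O | intermediate
3 | 2,3-dimethoxybenzene-1,4-diol | COc1c(O)ccc(O)c1OC | intermediate
4 | 2,3-dimethoxy-4-(methoxymethoxy)phenol | COCOc1ccc(O)c(OC)c1OC | intermediate
5 | 2-(hydroxymethyl)-5,6-dimethoxy-4-(methoxymethoxy)phenol (not isolated, as its magnesium salt) | OCc1cc(OCOC)c(OC)c(OC)c1O | intermediate
6 | 2-hydroxy-3,4-dimethoxy-5-(methoxymethoxy)benzaldehyde | O=Cc1cc(OCOC)c(OC)c(OC)c1O | intermediate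
7 | diethyl malonate | CCOC(=O)CC(=O)OCC | starting material
8 | diethyl 2-{[2-hydroxy-3,4-dimethoxy-5-(methoxymethoxy)phenyl]methylidene}propanedioate (not isolated) | CCOC(=O)C(=Cc1cc(OCOC)c(OC)c(OC)c1O)C(=O)OCC | intermediate
9 | ethyl 7,8-dimethoxy-6-(methoxymethoxy)-2-oxo-2H-chromene-3-carboxylate | CCOC(=O)C1=Cc2cc(OCOC)c(OC)c(OC)c2OC1=O | intermediate
10 | ethyl 7,8-dimethoxy-6-(methoxymethoxy)-2-oxochromane-3-carboxylate (racemic) | CCOC(=O)C1Cc2cc(OCOC)c(OC)c(OC)c2OC1=O | intermediate
11 | 2-[3-hydroxy-2-(hydroxymethyl)propyl]-5,6-dimethoxy-4-(methoxymethoxy)phenol | OCC(CO)Cc1cc(OCOC)c(OC)c(OC)c1O | intermediate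
12 | 2-[3-hydroxy-2-(hydroxymethyl)propyl]-5,6-dimethoxy-4-(methoxymethoxy)phenyl trifluoromethanesulfonate | OCC(CO)Cc1cc(OCOC)c(OC)c(OC)c1OS(=O)(=O)C(F)(F)F | intermediate
13 | [(3S)-7,8-dimethoxy-6-(methoxymethoxy)-3,4-dihydro-2H-chromen-3-yl]methanol | OC[C@H]1COc2c(cc(OCOC)c(OC)c2OC)C1 | intermediate
14 | (3R)-7,8-dimethoxy-6-(methoxymethoxy)-3,4-dihydro-2H-chromene-3-carbaldehyde | O=C[C@H]1COc2c(cc(OCOC)c(OC)c2OC)C1 | intermediate
15 | (3S)-3-(2,2-dibromoethenyl)-7,8-dimethoxy-6-(methoxymethoxy)-3,4-dihydro-2H-chromene | BrC(Br)=C[C@H]1COc2c(cc(OCOC)c(OC)c2OC)C1 | intermediate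
16 | dimethyl squarate (3,4-dimethoxycyclobut-3-ene-1,2-dione) | COC1=C(OC)C(=O)C1=O | starting material
17 | lithium 2-[(3S)-7,8-dimethoxy-6-(methoxymethoxy)-3,4-dihydro-2H-chromen-3-yl]ethynide (not isolated) | [Li]C#C[C@H]1COc2c(cc(OCOC)c(OC)c2OC)C1 | intermediate
18 | 4-hydroxy-2,3-dimethoxy-4-{[(3S)-7,8-dimethoxy-6-(methoxymethoxy)-3,4-dihydro-2H-chromen-3-yl]ethynyl}cyclobut-2-en-1-one (carbinol epimers) | COC1=C(OC)C(O)(C#C[C@H]2COc3c(cc(OCOC)c(OC)c3OC)C2)C1=O | intermediate
19 | (3Z)-4-hydroxy-2,3-dimethoxy-6-[(3S)-7,8-dimethoxy-6-(methoxymethoxy)-3,4-dihydro-2H-chromen-3-yl]hexa-1,3-dien-5-yn-1-one (not isolated) | O=C=C(OC)/C(OC)=C(/O)C#C[C@H]1COc2c(cc(OCOC)c(OC)c2OC)C1 | intermediate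
20 | 2,3-dimethoxy-5-[(3S)-7,8-dimethoxy-6-(methoxymethoxy)-3,4-dihydro-2H-chromen-3-yl]cyclohexa-2,5-diene-1,4-dione | COC1=C(OC)C(=O)C([C@H]2COc3c(cc(OCOC)c(OC)c3OC)C2)=CC1=O | intermediate
21 | 5-[(3S)-6-hydroxy-7,8-dimethoxy-3,4-dihydro-2H-chromen-3-yl]-2,3-dimethoxycyclohexa-2,5-diene-1,4-dione | COC1=C(OC)C(=O)C([C@H]2COc3c(cc(O)c(OC)c3OC)C2)=CC1=O | target

**Count and risks**

Total steps: 13. Longest linear sequence: 13 steps (1 to 21).

Steps most likely to fail:

Step 8 (the labelled step). Oxidative addition of the hindered, electron-rich triflate may be slow. Carbonate or alkoxide may cleave the S–O bond, or the triflyl group may move to an alkoxide and allow an uncatalysed, racemic Williamson closure. β-Hydride elimination from the alkoxo-palladium species or poor discrimination of the enantiotopic arms could also intervene. The fallback uses known chemistry, sets out from triol 11 and returns at 13. Lipase-catalysed monoacetylation (Burkholderia cepacia lipase or porcine pancreatic lipase, chosen for the required sense; vinyl acetate, t-BuOMe, rt) of the prochiral 1,3-diol should give (2R)-3-hydroxy-2-[2-hydroxy-3,4-dimethoxy-5-(methoxymethoxy)benzyl]propyl acetate F1. Intramolecular Mitsunobu etherification (PPh3, DIAD, THF, 0 °C) of the phenol onto the free CH2OH group then closes ring C through O1–C2 instead of O1–C8a, giving [(3R)-7,8-dimethoxy-6-(methoxymethoxy)-3,4-dihydro-2H-chromen-3-yl]methyl acetate F2. Methanolysis (K2CO3, MeOH, 0 °C) would deliver 13.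

Step 12. The enynylketene may close in the five-membered mode to an alkylidenecyclopentenedione, or the diradical may decay by intermolecular hydrogen abstraction. The fallback replaces the diradical pathway by a pericyclic one; it sets out from aldehyde 14 and returns at 20. Takai olefination (CrCl2, CHI3, THF, 0 °C) should give (3S)-3-[(E)-2-iodoethenyl]-7,8-dimethoxy-6-(methoxymethoxy)-3,4-dihydro-2H-chromene F3. Iodine–lithium exchange (t-BuLi, 2 equiv, Et2O, -78 °C) gives lithium (E)-2-[(3S)-7,8-dimethoxy-6-(methoxymethoxy)-3,4-dihydro-2H-chromen-3-yl]ethenide F4, which is added to 16 to give 4-hydroxy-2,3-dimethoxy-4-{(E)-2-[(3S)-7,8-dimethoxy-6-(methoxymethoxy)-3,4-dihydro-2H-chromen-3-yl]ethenyl}cyclobut-2-en-1-one F5. Heating in toluene (110 °C) brings about ring opening, six-electron electrocyclisation and tautomerisation to 2,3-dimethoxy-5-[(3S)-7,8-dimethoxy-6-(methoxymethoxy)-3,4-dihydro-2H-chromen-3-yl]benzene-1,4-diol F6. Ag2O in Et2O would then oxidise this hydroquinone to 20 without touching the fully etherified ring A.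

Step 13. Acid may degrade the quinone by nucleophilic attack on its vinylogous ester carbons, or the freed electron-rich phenol may be alkylated by the formaldehyde equivalent. The fallback moves the deprotection ahead of quinone formation; it sets out from dibromoolefin 15 and returns at 21. Acetal exchange (p-TsOH·H2O, MeOH, 40 °C), harmless to the dibromoalkene, gives (3S)-3-(2,2-dibromoethenyl)-7,8-dimethoxy-3,4-dihydro-2H-chromen-6-ol F7. Treatment with n-BuLi (3.0 equiv, THF, -78 °C) deprotonates the phenol and then carries the dibromoalkene through exchange, rearrangement and deprotonation to dilithium (3S)-3-ethynidyl-7,8-dimethoxy-3,4-dihydro-2H-chromen-6-olate F8, which is added to 16 to give 4-hydroxy-4-{[(3S)-6-hydroxy-7,8-dimethoxy-3,4-dihydro-2H-chromen-3-yl]ethynyl}-2,3-dimethoxycyclobut-2-en-1-one F9. Thermolysis in dilute p-xylene as in step 12 would then give 21 directly.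

Further compounds
F1 | step 8 | (2R)-3-hydroxy-2-[2-hydroxy-3,4-dimethoxy-5-(methoxymethoxy)benzyl]propyl acetate | CC(=O)OC[C@@H](CO)Cc1cc(OCOC)c(OC)c(OC)c1O
F2 | step 8 | [(3R)-7,8-dimethoxy-6-(methoxymethoxy)-3,4-dihydro-2H-chromen-3-yl]methyl acetate | CC(=O)OC[C@H]1COc2c(cc(OCOC)c(OC)c2OC)C1
F3 | step 12 | (3S)-3-[(E)-2-iodoethenyl]-7,8-dimethoxy-6-(methoxymethoxy)-3,4-dihydro-2H-chromene | I/C=C/[C@H]1COc2c(cc(OCOC)c(OC)c2OC)C1
F4 | step 12 | lithium (E)-2-[(3S)-7,8-dimethoxy-6-(methoxymethoxy)-3,4-dihydro-2H-chromen-3-yl]ethenide | [Li]/C=C/[C@H]1COc2c(cc(OCOC)c(OC)c2OC)C1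
F5 | step 12 | 4-hydroxy-2,3-dimethoxy-4-{(E)-2-[(3S)-7,8-dimethoxy-6-(methoxymethoxy)-3,4-dihydro-2H-chromen-3-yl]ethenyl}cyclobut-2-en-1-one | COC1=C(OC)C(O)(/C=C/[C@H]2COc3c(cc(OCOC)c(OC)c3OC)C2)C1=O
F6 | step 12 | 2,3-dimethoxy-5-[(3S)-7,8-dimethoxy-6-(methoxymethoxy)-3,4-dihydro-2H-chromen-3-yl]benzene-1,4-diol | COc1c(O)cc([C@H]2COc3c(cc(OCOC)c(OC)c3OC)C2)c(O)c1OC
F7 | step 13 | (3S)-3-(2,2-dibromoethenyl)-7,8-dimethoxy-3,4-dihydro-2H-chromen-6-ol | BrC(Br)=C[C@H]1COc2c(cc(O)c(OC)c2OC)C1
F8 | step 13 | dilithium (3S)-3-ethynidyl-7,8-dimethoxy-3,4-dihydro-2H-chromen-6-olate | [Li]C#C[C@H]1COc2c(cc(O[Li])c(OC)c2OC)C1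
F9 | step 13 | 4-hydroxy-4-{[(3S)-6-hydroxy-7,8-dimethoxy-3,4-dihydro-2H-chromen-3-yl]ethynyl}-2,3-dimethoxycyclobut-2-en-1-one | COC1=C(OC)C(O)(C#C[C@H]2COc3c(cc(O)c(OC)c3OC)C2)C1=O
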